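The pyridine ring of the isoquinoline is cut at C4a–C4 and N2–C3. This leaves a biaryl acetophenone E-oxime and an acetyl-substituted sulfoxonium ylide that serves as acetonyl carbene source. In one rhodium-catalysed operation the benzene ring is metalated, the carbene is inserted and the new ketone condenses with the oxime nitrogen, so the whole 1,3-dimethylpyridine ring appears as its N-oxide. The step exploits the substitution around C8a in the carbocyclic ring: C8 bears methoxy, so C4a holds the only C–H that the oxime nitrogen can reach. The precursor already contains the C7–C1' biaryl bond, the C8 methoxy group and the C1 methyl group.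

Key step: step 10

Assumption: the target string defines no configuration for the hindered C7–C1' axis, so all biaryl compounds are made and drawn as racemates.

Step 1
Reactants: 1 N,N-diethyl-2-methoxybenzamide; 2 3-bromo-2-methylprop-1-ene (methallyl bromide)
Product: 5 N,N-diethyl-2-methoxy-6-(2-methylprop-2-en-1-yl)benzamide, via 6-lithiobenzamide 3 (not isolated), via arylmagnesium bromide 4 (not isolated)
Conditions: s-BuLi, TMEDA, THF, −78 °C; MgBr2·OEt2, −78 °C → rt; 2, 0 °C → rt
Reagents that add atoms: none
Why: Directed ortho-metalation, in which the tertiary amide outranks the methoxy group as director so that H6 is removed, followed by exchange of lithium for magnesium to lower the basicity before allylation by 2, whose SN2 and SN2' pathways lead to the same product.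

Step 2
Reactants: 5 N,N-diethyl-2-methoxy-6-(2-methylprop-2-en-1-yl)benzamide
Product: 6 8-methoxy-3-methylnaphthalen-1-ol
Conditions: MeLi (2.2 equiv), THF, −78 °C → rt; 1 M HCl
Reagents that add atoms: none
Why: Anionic ring annulation of an ortho-allylbenzamide, in which the benzylic and allylic CH2 is deprotonated, the terminal carbon of the allyl anion acylates on the neighbouring amide in a six-membered closure, and loss of diethylamide with tautomerisation should give the naphthol.

Step 3
Reactants: 6 8-methoxy-3-methylnaphthalen-1-ol
Product: 7 1,8-dimethoxy-3-methylnaphthalene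
Conditions: MeI, K2CO3, DMF, rt → 40 °C
Reagents that add atoms: iodomethane CI
Why: Williamson ether synthesis, in which carbonate in a dipolar solvent frees the naphtholate from its hydrogen bond to the peri methoxy group and the naphtholate is methylated by SN2 attack on MeI.

Step 4
Reactants: 7 1,8-dimethoxy-3-methylnaphthalene
Product: 8 1-bromo-4,5-dimethoxy-2-methylnaphthalene
Conditions: NBS (1.0 equiv), MeCN, 0 °C, dark
Reagents that add atoms: N-bromosuccinimide O=C1CCC(=O)N1Br
Why: Electrophilic aromatic bromination, directed to C4 of 7 because it is an alpha position para to the C1 methoxy group and ortho to the methyl group in the more electron-rich ring, while ionic conditions in the dark spare the benzylic methyl group.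

Step 5
Reactants: 8 1-bromo-4,5-dimethoxy-2-methylnaphthalene
Product: 11 (4,5-dimethoxy-2-methylnaphthalen-1-yl)boronic acid, via naphthyllithium 9 (not isolated), via lithium triisopropoxyborate 10 (not isolated)
Conditions: n-BuLi, THF, −78 °C; B(OiPr)3, −78 °C → rt; 1 M HCl
Reagents that add atoms: triisopropyl borate CC(C)OB(OC(C)C)OC(C)C; water O
Why: Bromine–lithium exchange followed by borate trapping and hydrolysis; the exchange is much faster at −78 °C than deprotonation of the methyl or methoxy groups.

Step 6
Reactants: 12 1-(3-bromo-2-hydroxyphenyl)ethanone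
Product: 13 1-(3-bromo-2-methoxyphenyl)ethanone
Conditions: MeI, K2CO3, DMF, rt → 50 °C
Reagents that add atoms: iodomethane CI
Why: Williamson ether synthesis, in which carbonate in DMF breaks the hydrogen bond of the phenol to the acetyl group and the phenoxide is O-methylated, the base being too weak to C-methylate the ketone.

Step 7
Reactants: 11 (4,5-dimethoxy-2-methylnaphthalen-1-yl)boronic acid; 13 1-(3-bromo-2-methoxyphenyl)ethanone
Product: 14 1-[3-(4,5-dimethoxy-2-methylnaphthalen-1-yl)-2-methoxyphenyl]ethanone
Conditions: Pd(OAc)2 (3 mol %), SPhos (2-dicyclohexylphosphino-2',6'-dimethoxybiphenyl, 6 mol %), K3PO4, toluene/H2O, 100 °C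
Reagents that add atoms: none
Why: Suzuki–Miyaura coupling, in which zerovalent palladium with the bulky, electron-rich SPhos ligand suits biaryls with three ortho substituents and the aqueous phosphate medium leaves the methyl ketone alone.

Step 8
Reactants: 14 1-[3-(4,5-dimethoxy-2-methylnaphthalen-1-yl)-2-methoxyphenyl]ethanone
Product: 15 (E)-1-[3-(4,5-dimethoxy-2-methylnaphthalen-1-yl)-2-methoxyphenyl]ethanone oxime
Conditions: NH2OH·HCl, NaOAc, EtOH/H2O, 80 °C
Reagents that add atoms: hydroxylamine hydrochloride Cl.NO
Why: Oxime condensation under acetate buffering, reversible so that the C=N bond settles in the E geometry with OH anti to the bulky aryl group, any Z isomer being separated on silica and re-equilibrated with acid.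

Step 9
Reactants: 16 trimethylsulfoxonium iodide; 17 acetyl chloride
Product: 19 1-[dimethyl(oxo)-λ6-sulfanylidene]propan-2-one, via dimethylsulfoxonium methylide 18 (not isolated)
Conditions: 16 (3 equiv), KOtBu, THF, reflux; 17 (1 equiv), 0 °C → rt; filtration, no aqueous work-up
Reagents that add atoms: none
Why: C-acylation of the Corey–Chaykovsky methylide, in which 18 attacks the acid chloride at carbon and a second equivalent of 18 deprotonates the acylsulfoxonium salt to give the carbonyl-stabilised, water-soluble ylide.

Step 10
Reactants: 15 (E)-1-[3-(4,5-dimethoxy-2-methylnaphthalen-1-yl)-2-methoxyphenyl]ethanone oxime; 19 1-[dimethyl(oxo)-λ6-sulfanylidene]propan-2-one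
Product: 21 7-(4,5-dimethoxy-2-methylnaphthalen-1-yl)-8-methoxy-1,3-dimethylisoquinoline 2-oxide, via acetonyl oxime 20 (not isolated)
Conditions: [Cp*RhCl2]2 (4 mol %), AgSbF6 (16 mol %), PivOH (1 equiv), 19 (2 equiv, two portions), 1,2-dichloroethane, 90 °C, N2
Reagents that add atoms: none
Why: AgSbF6 strips chloride from [Cp*RhCl2]2 to give a cationic Cp*Rh complex of trivalent rhodium that binds the nitrogen lone pair of the E-oxime and, with pivalate as internal base (concerted metalation–deprotonation), cleaves the C6–H bond of the phenyl ring (future C4a) to form a five-membered rhodacycle; ylide 19 then binds through carbon, expels DMSO to leave a rhodium carbene, 1,1-migratory insertion of the aryl group makes C4a–C4, and protonolysis by PivOH releases 20 and returns the catalyst. The closest known reaction type is the Cp*Rh-catalysed C–H annulation of aryl ketoximes with diazo ketones or acyl sulfoxonium ylides as carbene sources, which gives isoquinoline N-oxides. The pyridine ring closes by 6-exo-trig attack of the oxime nitrogen of 20 on the ketone carbonyl (N2–C3), and acid-catalysed loss of water from the cyclic carbinol aromatises it to the N-oxide. No stereocentre is formed, and the racemic C7–C1' axis is a spectator. The step needs site selectivity, which the substrate secures: C8 is blocked by methoxy, so C4a carries the only C–H next to C8a, no naphthalene C–H can complete a five-membered chelate, and a second insertion is excluded because 21 has methyl groups at C1 and C3 and no free ortho C–H. PivOH is added because the metalation needs a carboxylate that the chloride/hexafluoroantimonate pair does not supply, and it also interconverts any Z-oxime with the reactive E form.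

Step 11
Reactants: 21 7-(4,5-dimethoxy-2-methylnaphthalen-1-yl)-8-methoxy-1,3-dimethylisoquinoline 2-oxide
Product: 22 7-(4,5-dimethoxy-2-methylnaphthalen-1-yl)-8-methoxy-1,3-dimethylisoquinoline
Conditions: Zn dust, sat. aq NH4Cl, THF, rt → 50 °C
Reagents that add atoms: none
Why: Zinc-mediated deoxygenation of a heteroaromatic N-oxide, in which electron transfer from zinc with NH4Cl as mild proton source cleaves only the N–O bond, and the absence of phosphorus chlorides rules out activation of the N-oxide toward chlorination at the C1 and C3 methyl groups.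

Compound list
1 | N,N-diethyl-2-methoxybenzamide | CCN(CC)C(=O)c1ccccc1OC | starting material
2 | 3-bromo-2-methylprop-1-ene | C=C(C)CBr | starting material
3 | [2-(diethylcarbamoyl)-3-methoxyphenyl]lithium | [Li]c1cccc(OC)c1C(=O)N(CC)CC | intermediate
4 | [2-(diethylcarbamoyl)-3-methoxyphenyl]magnesium bromide | Br[Mg]c1cccc(OC)c1C(=O)N(CC)CC | intermediate
5 | N,N-diethyl-2-methoxy-6-(2-methylprop-2-en-1-yl)benzamide | C=C(C)Cc1cccc(OC)c1C(=O)N(CC)CC | intermediate
6 | 8-methoxy-3-methylnaphthalen-1-ol | COc1cccc2cc(C)cc(O)c12 | intermediate
7 | 1,8-dimethoxy-3-methylnaphthalene | COc1cccc2cc(C)cc(OC)c12 | intermediate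
8 | 1-bromo-4,5-dimethoxy-2-methylnaphthalene | COc1cccc2c(Br)c(C)cc(OC)c12 | intermediate
9 | (4,5-dimethoxy-2-methylnaphthalen-1-yl)lithium | [Li]c1c(C)cc(OC)c2c(OC)cccc12 | intermediate
10 | lithium (4,5-dimethoxy-2-methylnaphthalen-1-yl)triisopropoxyborate | [Li+].CC(C)O[B-](OC(C)C)(OC(C)C)c1c(C)cc(OC)c2c(OC)cccc12 | intermediate
11 | (4,5-dimethoxy-2-methylnaphthalen-1-yl)boronic acid | OB(O)c1c(C)cc(OC)c2c(OC)cccc12 | intermediate
12 | 1-(3-bromo-2-hydroxyphenyl)ethanone | CC(=O)c1cccc(Br)c1O | starting material
13 | 1-(3-bromo-2-methoxyphenyl)ethanone | CC(=O)c1cccc(Br)c1OC | intermediate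
14 | 1-[3-(4,5-dimethoxy-2-methylnaphthalen-1-yl)-2-methoxyphenyl]ethanone (racemic axis) | CC(=O)c1cccc(-c2c(C)cc(OC)c3c(OC)cccc23)c1OC | intermediate
15 | (E)-1-[3-(4,5-dimethoxy-2-methylnaphthalen-1-yl)-2-methoxyphenyl]ethanone oxime | C/C(=N\O)c1cccc(-c2c(C)cc(OC)c3c(OC)cccc23)c1OC | intermediate
16 | trimethylsulfoxonium iodide | C[S+](C)(C)=O.[I-] | starting material
17 | acetyl chloride | CC(=O)Cl | starting material
18 | dimethylsulfoxonium methylide | C=S(C)(C)=O | intermediate
19 | 1-[dimethyl(oxo)-λ6-sulfanylidene]propan-2-one | CC(=O)C=S(C)(C)=O | intermediate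
20 | (E)-1-[3-(4,5-dimethoxy-2-methylnaphthalen-1-yl)-2-methoxy-6-(2-oxopropyl)phenyl]ethanone oxime | C/C(=N\O)c1c(CC(C)=O)ccc(-c2c(C)cc(OC)c3c(OC)cccc23)c1OC | intermediate
21 | 7-(4,5-dimethoxy-2-methylnaphthalen-1-yl)-8-methoxy-1,3-dimethylisoquinoline 2-oxide | COc1c(-c2c(C)cc(OC)c3c(OC)cccc23)ccc2cc(C)[n+]([O-])c(C)c12 | intermediate
22 | 7-(4,5-dimethoxy-2-methylnaphthalen-1-yl)-8-methoxy-1,3-dimethylisoquinoline | COc1c(-c2c(C)cc(OC)c3c(OC)cccc23)ccc2cc(C)nc(C)c12 | target

Total step count: 11. Longest linear sequence: 9 steps (1, 2, 3, 4, 5, 7, 8, 10, 11).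

Steps most likely to fail

Step 10. The C8 methoxy group, pressed by the naphthyl group, holds the oxime out of the plane of the benzene ring. Cyclometalation may therefore be slow, and protonation or thermal loss of the ylide could outrun carbene capture. Oxidative wear of the electron-rich naphthalene by the silver salt would be a second drain.
- The fallback moves the annulation ahead of the biaryl coupling. It sets out from 13, uses 19 and 11, and comes back at 21.
- Ketone 13 is condensed with NH2OH·HCl/NaOAc to (E)-1-(3-bromo-2-methoxyphenyl)ethanone oxime F1.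
- F1 is annulated with 19 under the catalyst system of step 10, through (E)-1-[3-bromo-2-methoxy-6-(2-oxopropyl)phenyl]ethanone oxime F2, to 7-bromo-8-methoxy-1,3-dimethylisoquinoline 2-oxide F3.
- This cheap, naphthalene-free substrate allows higher catalyst loading and more ylide, and aryl bromides are inert to trivalent rhodium.
- Suzuki–Miyaura coupling of F3 with 11 (Pd(OAc)2, SPhos, K3PO4, toluene/H2O) then gives 21.

Step 7. Protodeboronation of the hindered, electron-rich boronic acid may compete with slow transmetalation.
- The fallback reverses the polarity of the coupling. It sets out from 13 and 8 and comes back at 14, and step 5 is no longer needed.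
- Miyaura borylation of 13 (bis(pinacolato)diboron, PdCl2(dppf), KOAc, dioxane, 90 °C) gives 1-[2-methoxy-3-(4,4,5,5-tetramethyl-1,3,2-dioxaborolan-2-yl)phenyl]ethanone F4. This boronate carries a single ortho substituent and an electron-poor ring.
- F4 is coupled with bromide 8 (Pd(OAc)2, SPhos, K3PO4, dioxane/H2O) to give 14.

Step 4. Positional control may be lost, with bromination spilling to the position para to the other methoxy group or going on to double bromination.
- The fallback brominates before the second methylation. It sets out from 6 and comes back at 8.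
- In 6 the free hydroxyl group is a far stronger para director than either methoxy group, so NBS in MeCN at −20 °C should give 4-bromo-8-methoxy-3-methylnaphthalen-1-ol F5.
- F5 is O-methylated (MeI, K2CO3, DMF) to give 8.

Further compounds
F1 | step 10 | (E)-1-(3-bromo-2-methoxyphenyl)ethanone oxime | C/C(=N\O)c1cccc(Br)c1OC
F2 | step 10 | (E)-1-[3-bromo-2-methoxy-6-(2-oxopropyl)phenyl]ethanone oxime | C/C(=N\O)c1c(CC(C)=O)ccc(Br)c1OC
F3 | step 10 | 7-bromo-8-methoxy-1,3-dimethylisoquinoline 2-oxide | COc1c(Br)ccc2cc(C)[n+]([O-])c(C)c12
F4 | step 7 | 1-[2-methoxy-3-(4,4,5,5-tetramethyl-1,3,2-dioxaborolan-2-yl)phenyl]ethanone | CC(=O)c1cccc(B2OC(C)(C)C(C)(C)O2)c1OC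
F5 | step 4 | 4-bromo-8-methoxy-3-methylnaphthalen-1-ol | COc1cccc2c(Br)c(C)cc(O)c12
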